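The vessel is closed, stirred and isothermal, and holds a charge of starting material with capture agent; read target throughout as a fraction of that charge.

| flask | starting material | capture agent | remark | time |
|---|---|---|---|---|
| south-east | 12 mM | 0.60 mM | the very flask that is asked about, followed so far |  |
| east | 6 mM | 0.60 mM | run made earlier |  |
| flask | 12 mM | 0.600 mM |  | 20 min |

| south-east: time / min | south-east: target / % | east: time / min | east: target / % |
|---|---|---|---|
| 0.833 | 13.2 | 0.833 | 15.0 |
| 1.00 | 15.4 | 1.33 | 18.7 |
| 2.00 | 22.7 | 3.00 | 24.6 |
| 2.50 | 23.7 | 5.00 | 22.4 |
| 4.00 | 22.5 | 10.0 | 8.8 |
| 6.00 | 18.1 | 20.0 | 0.4 |

(each reading ± 0.5 percentage points)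

- steps under discussion: starting material <-> intermediate A; intermediate A -> side product A; starting material -> target; intermediate A <-> intermediate B; intermediate B -> side product B; target -> over-reaction product; capture agent + intermediate B -> trapped intermediate

* time, not beyond 20 min, at which the flask holds most target
* the amount of target, in percent of the starting material charged, at that time

Draw the curve of this flask, the south-east run, from its own readings. Begin with the chord to the first reading, 0.158 min⁻¹ of the charge. Then find the knee: between 2.00 min and 2.50 min the gain has shrunk to 0.0200 min⁻¹, and between 2.50 min and 4.00 min it has turned into a loss of 0.00800 min⁻¹. Set each slope at the middle of its interval and let the line between them cross zero, which by my reckoning puts the peak at 2.96 min, and the shrinking gain after 2.50 min lifts the reading of 23.7% to 24.0%.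

These readings stop too early for the tail, so borrow the east run, which at half the starting material and the same capture agent tops its target readings at 24.6%, about as high as the south-east run. From its fall between 5.00 min and 10.0 min read the tail halving time, the apparent half-life of target, 3.71 min. Count it forward from 18.1% at 6.00 min: the 3.77 halvings up to 20 min leave 1.32%, less than the peak, so commit to the early maximum.

The forecast, from the same runs, says 24% at 2.9 min, noting that “its time is less certain than its height”. The flask gives 24.3% at 3.03 min.

    starting material ⇌ intermediate A (K = 0.390, k = 0.00150 s⁻¹)
    intermediate A → side product A (k = 0.00570 s⁻¹)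
    starting material → target (k = 0.00370 s⁻¹)
    intermediate A ⇌ intermediate B (K = 0.350, k = 0.00850 s⁻¹)
    intermediate B → side product B (k = 0.00340 s⁻¹)
    target → over-reaction product (k = 0.00630 s⁻¹)
    capture agent + intermediate B → trapped intermediate (k = 0.240 L mol⁻¹ s⁻¹)

Capture of intermediate B makes no difference to that height, with trapped intermediate at 0.0311% at 3.03 min. Target in the flask stands at 0.902% at 20.0 min, less than the 1.32% of target counted for that time, so target in the flask falls somewhat quicker over that stretch than the borrowed halving time says. Count on for target in the same flask read at 50 min: the 8.09 further halvings leave 0.00332% of target, and that reading gives 0% of target.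

All runs come from a simulation with constants of no real substance; the scatter is artificial.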